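**Retrosynthetic overview**

- The strategy rests on ring A of the flavonol (C4a, C5, C6, C7, C8, C8a): a fully substituted resorcinol-type ring with OH on C5, H on C6, O on C7 and prenyl on C8, fused through C4a=C8a to pyranone ring C.
- Ring A is cut into a (pyranonyl)(prenyl)ketene and (triisopropylsilyloxy)acetylene; forward, one ketene–alkyne benzannulation makes C5–C6, C7–C8 and C4a–C5. Ring A is therefore formed last, on a finished ring C that already carries ring B.
- The ketene comes from Wolff rearrangement of an α-prenyl α-diazoketone on pyranone C2 (future C8a); the neighbouring C3–H is the future C4a.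
- The diazoketone comes from kojic acid (ring C): C6 bromination, Suzuki coupling with the ring B boronate (from 4-bromophenol by ortho-prenylation), then CH2OH → CHO → homoprenyl carbinol → ketone → detrifluoroacetylative diazo transfer.
- Endgame: desilylation at O7, then cleavage of the MOM ethers at O3 and O4'.

Key step: step 12

Abbreviations: prenyl = 3-methylbut-2-en-1-yl; MOM = methoxymethyl; TIPS = triisopropylsilyl; Ar = 4-(methoxymethoxy)-3-prenylphenyl.

Assumption: (triisopropylsilyloxy)acetylene is treated as not purchasable and is made in step 11; kojic acid is taken to brominate at C6, the free position ortho to its enolic hydroxyl.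

**Route**

Step 1
Reactants: 1 kojic acid (5-hydroxy-2-(hydroxymethyl)-4H-pyran-4-one)
Product: 2 2-bromo-3-hydroxy-6-(hydroxymethyl)-4H-pyran-4-one
Conditions: NBS, DMF, 0 °C → rt, dark
Reagents that add atoms: N-bromosuccinimide, O=C1CCC(=O)N1Br
Why: The enolic hydroxyl makes the pyranone react like a phenol, so electrophilic bromination should go to its only free ortho position (C6 of kojic acid), as in the Mannich and azo-coupling chemistry of kojic acid.

Step 2
Reactants: 2 2-bromo-3-hydroxy-6-(hydroxymethyl)-4H-pyran-4-one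
Product: 3 2-bromo-6-(hydroxymethyl)-3-(methoxymethoxy)-4H-pyran-4-one
Conditions: MOMCl, K2CO3, DMF, 0 °C → rt
Reagents that add atoms: chloromethyl methyl ether, COCCl
Why: Williamson-type O-alkylation in which carbonate deprotonates only the acidic enolic hydroxyl, so the neutral primary alcohol and the vinylogous acyl bromide should stay untouched.

Step 3
Reactants: 4 4-bromophenol; 5 prenyl bromide (1-bromo-3-methylbut-2-ene)
Product: 6 4-bromo-2-prenylphenol
Conditions: NaH, toluene, 0 °C → rt
Reagents that add atoms: none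
Why: ortho-C-alkylation of a sodium phenoxide held as a tight ion pair in a non-polar solvent, with the para position blocked by bromine and the O-prenyl ether as a separable by-product.

Step 4
Reactants: 6 4-bromo-2-prenylphenol
Product: 7 4-bromo-1-(methoxymethoxy)-2-prenylbenzene
Conditions: MOMCl, i-Pr2NEt, CH2Cl2, 0 °C → rt
Reagents that add atoms: chloromethyl methyl ether, COCCl
Why: Standard MOM ether formation on a phenol, giving a group that withstands the organometallic and basic steps ahead.

Step 5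
Reactants: 7 4-bromo-1-(methoxymethoxy)-2-prenylbenzene
Product: 8 2-[4-(methoxymethoxy)-3-prenylphenyl]-4,4,5,5-tetramethyl-1,3,2-dioxaborolane
Conditions: B2pin2, Pd(dppf)Cl2, KOAc, 1,4-dioxane, 90 °C
Reagents that add atoms: bis(pinacolato)diboron, CC1(C)OB(OC1(C)C)B1OC(C)(C)C(C)(C)O1
Why: Miyaura borylation of an aryl bromide, to which the MOM ether and the trisubstituted alkene are inert.

Step 6
Reactants: 3 2-bromo-6-(hydroxymethyl)-3-(methoxymethoxy)-4H-pyran-4-one; 8 2-[4-(methoxymethoxy)-3-prenylphenyl]-4,4,5,5-tetramethyl-1,3,2-dioxaborolane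
Product: 9 2-Ar-6-(hydroxymethyl)-3-(methoxymethoxy)-4H-pyran-4-one
Conditions: Pd(dppf)Cl2, K2CO3, 1,4-dioxane–H2O, 80 °C
Reagents that add atoms: none
Why: Suzuki–Miyaura coupling in which the C–Br bond of the vinylogous acyl bromide adds readily to zerovalent palladium and the free primary alcohol is tolerated.

Step 7
Reactants: 9 2-Ar-6-(hydroxymethyl)-3-(methoxymethoxy)-4H-pyran-4-one
Product: 10 6-Ar-5-(methoxymethoxy)-4-oxo-4H-pyran-2-carbaldehyde
Conditions: Dess–Martin periodinane, CH2Cl2, 0 °C → rt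
Reagents that add atoms: none
Why: Dess–Martin oxidation of the activated primary alcohol to the aldehyde under near-neutral conditions that leave the MOM ethers and the prenyl alkene alone.

Step 8
Reactants: 10 6-Ar-5-(methoxymethoxy)-4-oxo-4H-pyran-2-carbaldehyde; 11 5-bromo-2-methylpent-2-ene
Product: 13 rac-2-Ar-6-(1-hydroxy-5-methylhex-4-en-1-yl)-3-(methoxymethoxy)-4H-pyran-4-one, via (4-methylpent-3-en-1-yl)magnesium bromide 12 (not isolated)
Conditions: 11, Mg, THF, rt; then 10, THF, −78 °C; aq. NH4Cl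
Reagents that add atoms: none
Why: Grignard 1,2-addition to an aldehyde that is far more electrophilic at −78 °C than the vinylogous-ester carbonyl of the pyranone; the new carbinol centre is racemic and is erased in step 9.

Step 9
Reactants: 13 rac-2-Ar-6-(1-hydroxy-5-methylhex-4-en-1-yl)-3-(methoxymethoxy)-4H-pyran-4-one
Product: 14 2-Ar-3-(methoxymethoxy)-6-(5-methylhex-4-enoyl)-4H-pyran-4-one
Conditions: Dess–Martin periodinane, CH2Cl2, rt
Reagents that add atoms: none
Why: Dess–Martin oxidation of a secondary alcohol to the ketone without acid or base that could harm the pyranone or the MOM ethers.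

Step 10
Reactants: 14 2-Ar-3-(methoxymethoxy)-6-(5-methylhex-4-enoyl)-4H-pyran-4-one
Product: 16 1-[6-Ar-5-(methoxymethoxy)-4-oxo-4H-pyran-2-yl]-2-diazo-5-methylhex-4-en-1-one, via trifluoroacetyl diketone 15 (not isolated)
Conditions: LiN(SiMe3)2, THF, −78 °C; CF3CO2CH2CF3, −78 °C; 5% aq. HCl work-up; then MsN3, Et3N, H2O, MeCN, rt
Reagents that add atoms: methanesulfonyl azide, CS(=O)(=O)N=[N+]=[N-]
Why: Detrifluoroacetylative diazo transfer, in which the single enolisable position of the ketone is trifluoroacetylated and the activated 1,3-diketone then takes the diazo group from the sulfonyl azide with loss of the trifluoroacetyl group, an activation a simple ketone needs for Regitz-type transfer.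

Step 11
Reactants: 17 acetylene
Product: 20 (triisopropylsilyloxy)acetylene, via lithium acetylide 18 (not isolated), via lithium ethynolate 19 (not isolated)
Conditions: n-BuLi, THF, −78 °C (17 in excess); LiOOt-Bu (from t-BuOOH and LiN(SiMe3)2, THF, −78 °C), −78 → 0 °C; then i-Pr3SiOTf, −78 → 0 °C
Reagents that add atoms: tert-butyl hydroperoxide (used as its lithium salt), CC(C)(C)OO; triisopropylsilyl trifluoromethanesulfonate, CC(C)[Si](C(C)C)(C(C)C)OS(=O)(=O)C(F)(F)F
Why: Oxidation of a lithium acetylide by lithium tert-butyl peroxide to the ynolate followed by O-silylation with a bulky silyl triflate is the standard entry to 1-siloxyalkynes and is applied here to the parent acetylide.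

Step 12
Reactants: 16 1-[6-Ar-5-(methoxymethoxy)-4-oxo-4H-pyran-2-yl]-2-diazo-5-methylhex-4-en-1-one; 20 (triisopropylsilyloxy)acetylene
Product: 24 5-hydroxy-3-(methoxymethoxy)-2-[4-(methoxymethoxy)-3-prenylphenyl]-8-prenyl-7-(triisopropylsilyloxy)-4H-chromen-4-one, via pyranonyl prenyl ketene 21 (not isolated), via siloxycyclobutenone 22 (not isolated), via dienylketene 23 (not isolated)
Conditions: 20 (2 equiv), hν (blue LEDs, ca. 440 nm), ClCH2CH2Cl, rt; then 80 °C
Reagents that add atoms: none
Why: Proposed new method: light expels N2 from 16 and the pyranonyl group migrates from the acyl carbon to the diazo carbon (Wolff rearrangement), so that ketene 21 has the pyranone C2=C3 bond as its vinyl unit and the prenyl group on the future C8; the closest known reaction is the Danheiser benzannulation of α,β-unsaturated and aryl α-diazoketones with siloxyalkynes, which has not been run with a 4-pyranone as the vinyl partner. The nucleophilic CH terminus of 20 attacks the ketene carbonyl carbon and the [2+2] cycloaddition gives cyclobutenone 22 (bonds C5–C6 and C7–C8), whose 4π electrocyclic opening on warming gives dienylketene 23. Ring A is then closed by 6π electrocyclisation of 23, the ketene carbon bonding to the hydrogen-bearing pyranone C3 (bond C4a–C5), and the cyclohexadienone so formed, whose C4a–H lies between two carbonyl groups, should tautomerise at once to the chelated C5 phenol. No stereocentre is formed. Two selectivities are needed: Wolff migration must beat the 1,2-hydride shift from the prenyl CH2 (direct photolysis rather than metal-carbene formation favours migration, and the dienone is the expected by-product), and the [2+2] regiochemistry is fixed by the polarisation of the ynol ether; because every ring A substituent is set by the connectivity of 16 and 20, no 6- versus 8-prenyl or O5 versus O7 question arises. Visible light is chosen because the diazoketone absorbs there, whereas the pyranone and the flavone product, which rearrange or degrade under ultraviolet light, do not.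

Step 13
Reactants: 24 5-hydroxy-3-(methoxymethoxy)-2-[4-(methoxymethoxy)-3-prenylphenyl]-8-prenyl-7-(triisopropylsilyloxy)-4H-chromen-4-one
Product: 25 5,7-dihydroxy-3-(methoxymethoxy)-2-[4-(methoxymethoxy)-3-prenylphenyl]-8-prenyl-4H-chromen-4-one
Conditions: Bu4NF, AcOH, THF, 0 °C
Reagents that add atoms: none
Why: Fluoride cleavage of the aryl silyl ether, buffered with acetic acid so that the phenoxide is not exposed to base-promoted air oxidation, while the MOM ethers are inert.

Step 14
Reactants: 25 5,7-dihydroxy-3-(methoxymethoxy)-2-[4-(methoxymethoxy)-3-prenylphenyl]-8-prenyl-4H-chromen-4-one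
Product: 26 broussoflavonol F (3,5,7-trihydroxy-2-(4-hydroxy-3-prenylphenyl)-8-prenyl-4H-chromen-4-one)
Conditions: 3 M aq. HCl, MeOH, 40 °C
Reagents that add atoms: none
Why: Acid-catalysed acetal exchange of both MOM ethers with methanol, run dilute and warm rather than hot so that the ortho-prenylphenols should not cyclise to dimethylchromans.

**Compound list**

1 | kojic acid, 5-hydroxy-2-(hydroxymethyl)-4H-pyran-4-one | O=c1cc(CO)occ1O | starting material
2 | 2-bromo-3-hydroxy-6-(hydroxymethyl)-4H-pyran-4-one | O=c1cc(CO)oc(Br)c1O | intermediate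
3 | 2-bromo-6-(hydroxymethyl)-3-(methoxymethoxy)-4H-pyran-4-one | COCOc1c(Br)oc(CO)cc1=O | intermediate
4 | 4-bromophenol | Oc1ccc(Br)cc1 | starting material
5 | prenyl bromide, 1-bromo-3-methylbut-2-ene | CC(C)=CCBr | starting material
6 | 4-bromo-2-(3-methylbut-2-en-1-yl)phenol | CC(C)=CCc1cc(Br)ccc1O | intermediate
7 | 4-bromo-1-(methoxymethoxy)-2-(3-methylbut-2-en-1-yl)benzene | COCOc1ccc(Br)cc1CC=C(C)C | intermediate
8 | 2-[4-(methoxymethoxy)-3-(3-methylbut-2-en-1-yl)phenyl]-4,4,5,5-tetramethyl-1,3,2-dioxaborolane | COCOc1ccc(B2OC(C)(C)C(C)(C)O2)cc1CC=C(C)C | intermediate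
9 | 6-(hydroxymethyl)-3-(methoxymethoxy)-2-[4-(methoxymethoxy)-3-(3-methylbut-2-en-1-yl)phenyl]-4H-pyran-4-one | COCOc1c(-c2ccc(OCOC)c(CC=C(C)C)c2)oc(CO)cc1=O | intermediate
10 | 5-(methoxymethoxy)-6-[4-(methoxymethoxy)-3-(3-methylbut-2-en-1-yl)phenyl]-4-oxo-4H-pyran-2-carbaldehyde | COCOc1c(-c2ccc(OCOC)c(CC=C(C)C)c2)oc(C=O)cc1=O | intermediate
11 | 5-bromo-2-methylpent-2-ene | CC(C)=CCCBr | starting material
12 | (4-methylpent-3-en-1-yl)magnesium bromide | CC(C)=CCC[Mg]Br | intermediate
13 | rac-6-(1-hydroxy-5-methylhex-4-en-1-yl)-3-(methoxymethoxy)-2-[4-(methoxymethoxy)-3-(3-methylbut-2-en-1-yl)phenyl]-4H-pyran-4-one | COCOc1c(-c2ccc(OCOC)c(CC=C(C)C)c2)oc(C(O)CCC=C(C)C)cc1=O | intermediate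
14 | 3-(methoxymethoxy)-2-[4-(methoxymethoxy)-3-(3-methylbut-2-en-1-yl)phenyl]-6-(5-methylhex-4-enoyl)-4H-pyran-4-one | COCOc1c(-c2ccc(OCOC)c(CC=C(C)C)c2)oc(C(=O)CCC=C(C)C)cc1=O | intermediate
15 | rac-4,4,4-trifluoro-1-[5-(methoxymethoxy)-6-[4-(methoxymethoxy)-3-(3-methylbut-2-en-1-yl)phenyl]-4-oxo-4H-pyran-2-yl]-2-(3-methylbut-2-en-1-yl)butane-1,3-dione | COCOc1c(-c2ccc(OCOC)c(CC=C(C)C)c2)oc(C(=O)C(CC=C(C)C)C(=O)C(F)(F)F)cc1=O | intermediate
16 | 2-diazo-1-[5-(methoxymethoxy)-6-[4-(methoxymethoxy)-3-(3-methylbut-2-en-1-yl)phenyl]-4-oxo-4H-pyran-2-yl]-5-methylhex-4-en-1-one | COCOc1c(-c2ccc(OCOC)c(CC=C(C)C)c2)oc(C(=O)C(=[N+]=[N-])CC=C(C)C)cc1=O | intermediate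
17 | acetylene | C#C | starting material
18 | lithium acetylide | [Li+].[C-]#C | intermediate
19 | lithium ethynolate | [Li+].[O-]C#C | intermediate
20 | (triisopropylsilyloxy)acetylene, ethynyloxy(triisopropyl)silane | C#CO[Si](C(C)C)(C(C)C)C(C)C | intermediate
21 | [5-(methoxymethoxy)-6-[4-(methoxymethoxy)-3-(3-methylbut-2-en-1-yl)phenyl]-4-oxo-4H-pyran-2-yl](3-methylbut-2-en-1-yl)ketene | COCOc1c(-c2ccc(OCOC)c(CC=C(C)C)c2)oc(C(CC=C(C)C)=C=O)cc1=O | intermediate
22 | rac-4-[5-(methoxymethoxy)-6-[4-(methoxymethoxy)-3-(3-methylbut-2-en-1-yl)phenyl]-4-oxo-4H-pyran-2-yl]-4-(3-methylbut-2-en-1-yl)-3-(triisopropylsilyloxy)cyclobut-2-en-1-one | COCOc1c(-c2ccc(OCOC)c(CC=C(C)C)c2)oc(C2(CC=C(C)C)C(=O)C=C2O[Si](C(C)C)(C(C)C)C(C)C)cc1=O | intermediate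
23 | (3E)-4-[5-(methoxymethoxy)-6-[4-(methoxymethoxy)-3-(3-methylbut-2-en-1-yl)phenyl]-4-oxo-4H-pyran-2-yl]-7-methyl-3-(triisopropylsilyloxy)octa-1,3,6-trien-1-one (pyranonyl group cis to the ketene arm) | COCOc1c(-c2ccc(OCOC)c(CC=C(C)C)c2)oc(/C(CC=C(C)C)=C(/O[Si](C(C)C)(C(C)C)C(C)C)C=C=O)cc1=O | intermediate
24 | 5-hydroxy-3-(methoxymethoxy)-2-[4-(methoxymethoxy)-3-(3-methylbut-2-en-1-yl)phenyl]-8-(3-methylbut-2-en-1-yl)-7-(triisopropylsilyloxy)-4H-chromen-4-one | CC(C)=CCc1cc(-c2oc3c(CC=C(C)C)c(O[Si](C(C)C)(C(C)C)C(C)C)cc(O)c3c(=O)c2OCOC)ccc1OCOC | intermediate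
25 | 5,7-dihydroxy-3-(methoxymethoxy)-2-[4-(methoxymethoxy)-3-(3-methylbut-2-en-1-yl)phenyl]-8-(3-methylbut-2-en-1-yl)-4H-chromen-4-one | CC(C)=CCc1cc(-c2oc3c(CC=C(C)C)c(O)cc(O)c3c(=O)c2OCOC)ccc1OCOC | intermediate
26 | broussoflavonol F, 3,5,7-trihydroxy-2-[4-hydroxy-3-(3-methylbut-2-en-1-yl)phenyl]-8-(3-methylbut-2-en-1-yl)-4H-chromen-4-one | CC(C)=CCc1cc(-c2oc3c(CC=C(C)C)c(O)cc(O)c3c(=O)c2O)ccc1O | target

**Step count and risks**

Total step count: 14. Longest linear sequence: 11 steps (steps 3, 4, 5, 6, 7, 8, 9, 10, 12, 13, 14, from 4-bromophenol).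

Steps most likely to fail:

1. Step 12 (benzannulation). The excited diazoketone may lose its way by 1,2-hydride shift from the prenyl CH2 instead of Wolff migration. The pyranone chromophore may photodegrade. The dienylketene may fail to close onto the electron-poor pyranone C3 and be diverted. The fallback uses known chemistry only: ring A is bought rather than built, and the 8-prenyl group is placed by a Claisen–Cope shift from O5.
   - It sets out from aryl bromide 7: n-BuLi, THF, −78 °C, then DMF should give 4-(methoxymethoxy)-3-prenylbenzaldehyde F1.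
   - Purchased 2',4',6'-trihydroxyacetophenone is protected at the 4'-hydroxyl (MOMCl, i-Pr2NEt, CH2Cl2, 0 °C) to 1-[2,6-dihydroxy-4-(methoxymethoxy)phenyl]ethan-1-one F2. One chelated hydroxyl is then O-prenylated with 5 (K2CO3, acetone) to 1-[2-hydroxy-4-(methoxymethoxy)-6-(prenyloxy)phenyl]ethan-1-one F3.
   - Claisen–Schmidt condensation of F3 with F1 (KOH, EtOH–H2O, rt) should give (E)-1-[2-hydroxy-4-(methoxymethoxy)-6-(prenyloxy)phenyl]-3-[4-(methoxymethoxy)-3-prenylphenyl]prop-2-en-1-one F4.
   - Algar–Flynn–Oyamada oxidation (H2O2, NaOH, MeOH, 0 °C; the para-alkoxy group of ring B favours flavonol over aurone) should give 3-hydroxy-7-(methoxymethoxy)-2-[4-(methoxymethoxy)-3-prenylphenyl]-5-(prenyloxy)-4H-chromen-4-one F5.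
   - MOMCl and i-Pr2NEt cap the 3-hydroxyl to give 3,7-bis(methoxymethoxy)-2-[4-(methoxymethoxy)-3-prenylphenyl]-5-(prenyloxy)-4H-chromen-4-one F6.
   - Eu(fod)3 (catalytic, PhCl, 85 °C) should move the prenyl group from O5 over C6 to C8 (para-Claisen–Cope rearrangement) to give 5-hydroxy-3,7-bis(methoxymethoxy)-2-[4-(methoxymethoxy)-3-prenylphenyl]-8-prenyl-4H-chromen-4-one F7.
   - F7 under the conditions of step 14 comes back to the route at 26.

2. Step 11 (parent silyl ynol ether). Monolithium acetylide may disproportionate to the dilithium salt on warming, the ynolate may be silylated on carbon or twice, and the product may undergo silyl shift to the silylketene on distillation. The fallback delivers the C6–C7 unit from an alkyl ynol ether whose alkyl group is also fluoride-labile, made by the dichlorovinyl ether route.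
   - 2-(Trimethylsilyl)ethanol, KH and trichloroethylene (THF, −50 °C → rt) should give (E)-1,2-dichlorovinyl 2-(trimethylsilyl)ethyl ether F8.
   - n-BuLi (2.2 equiv, THF, −78 → −40 °C) and a methanol quench should give [2-(ethynyloxy)ethyl]trimethylsilane F9.
   - The fallback sets out from diazoketone 16, which with F9 under the conditions of step 12 should give 5-hydroxy-3-(methoxymethoxy)-2-[4-(methoxymethoxy)-3-prenylphenyl]-8-prenyl-7-[2-(trimethylsilyl)ethoxy]-4H-chromen-4-one F10.
   - Bu4NF (THF, 50 °C) should cleave this ether by β-elimination, the vinylogous carboxylate at O7 being a good leaving group, and so comes back to the route at 25.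

3. Step 3 (C-prenylation of the phenoxide). The ambident phenoxide may alkylate on oxygen or twice, and the product may cyclise to the chroman on acidic work-up. The fallback installs the ortho side chain by a sigmatropic shift and adjusts it by metathesis.
   - It sets out from 4-bromophenol 4: allyl bromide, K2CO3, acetone should give 1-(allyloxy)-4-bromobenzene F11.
   - Aromatic Claisen rearrangement (neat, 190 °C) should give 2-allyl-4-bromophenol F12.
   - MOM protection as in step 4 should give 2-allyl-4-bromo-1-(methoxymethoxy)benzene F13.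
   - Cross-metathesis with 2-methylbut-2-ene (second-generation Grubbs catalyst, CH2Cl2, 40 °C) comes back to the route at 7.

**Further compounds**

F1 | step 12 | 4-(methoxymethoxy)-3-(3-methylbut-2-en-1-yl)benzaldehyde | COCOc1ccc(C=O)cc1CC=C(C)C
F2 | step 12 | 1-[2,6-dihydroxy-4-(methoxymethoxy)phenyl]ethan-1-one | CC(=O)c1c(O)cc(OCOC)cc1O
F3 | step 12 | 1-[2-hydroxy-4-(methoxymethoxy)-6-(3-methylbut-2-en-1-yloxy)phenyl]ethan-1-one | CC(=O)c1c(O)cc(OCOC)cc1OCC=C(C)C
F4 | step 12 | (E)-1-[2-hydroxy-4-(methoxymethoxy)-6-(3-methylbut-2-en-1-yloxy)phenyl]-3-[4-(methoxymethoxy)-3-(3-methylbut-2-en-1-yl)phenyl]prop-2-en-1-one | O=C(/C=C/c1ccc(OCOC)c(CC=C(C)C)c1)c1c(O)cc(OCOC)cc1OCC=C(C)C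
F5 | step 12 | 3-hydroxy-7-(methoxymethoxy)-2-[4-(methoxymethoxy)-3-(3-methylbut-2-en-1-yl)phenyl]-5-(3-methylbut-2-en-1-yloxy)-4H-chromen-4-one | COCOc1cc(OCC=C(C)C)c2c(=O)c(O)c(-c3ccc(OCOC)c(CC=C(C)C)c3)oc2c1
F6 | step 12 | 3,7-bis(methoxymethoxy)-2-[4-(methoxymethoxy)-3-(3-methylbut-2-en-1-yl)phenyl]-5-(3-methylbut-2-en-1-yloxy)-4H-chromen-4-one | COCOc1cc(OCC=C(C)C)c2c(=O)c(OCOC)c(-c3ccc(OCOC)c(CC=C(C)C)c3)oc2c1
F7 | step 12 | 5-hydroxy-3,7-bis(methoxymethoxy)-2-[4-(methoxymethoxy)-3-(3-methylbut-2-en-1-yl)phenyl]-8-(3-methylbut-2-en-1-yl)-4H-chromen-4-one | COCOc1cc(O)c2c(=O)c(OCOC)c(-c3ccc(OCOC)c(CC=C(C)C)c3)oc2c1CC=C(C)C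
F8 | step 11 | (E)-1,2-dichlorovinyl 2-(trimethylsilyl)ethyl ether | Cl/C=C(/Cl)OCC[Si](C)(C)C
F9 | step 11 | [2-(ethynyloxy)ethyl]trimethylsilane | C#COCC[Si](C)(C)C
F10 | step 11 | 5-hydroxy-3-(methoxymethoxy)-2-[4-(methoxymethoxy)-3-(3-methylbut-2-en-1-yl)phenyl]-8-(3-methylbut-2-en-1-yl)-7-[2-(trimethylsilyl)ethoxy]-4H-chromen-4-one | CC(C)=CCc1cc(-c2oc3c(CC=C(C)C)c(OCC[Si](C)(C)C)cc(O)c3c(=O)c2OCOC)ccc1OCOC
F11 | step 3 | 1-(allyloxy)-4-bromobenzene | C=CCOc1ccc(Br)cc1
F12 | step 3 | 2-allyl-4-bromophenol | C=CCc1cc(Br)ccc1O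
F13 | step 3 | 2-allyl-4-bromo-1-(methoxymethoxy)benzene | COCOc1ccc(Br)cc1CC=C
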